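The ten-membered carbocycle is opened at C1–C10 (germacrane numbering: C1 ketone carbon, C10 quaternary O,Me-bearing carbon, C14 its methyl, C3 the enol-ether carbon of furanone ring O/C3/C2/C1/C10). Because C10 carries methyl and ether oxygen beside the C1 ketone, it is stored as a 2-iodoalkene and C1 as an aldehyde: an intramolecular Nozaki–Hiyama–Kishi reaction of open-chain iodo aldehyde 16 (trans-lactone, β-hydroxy aldehyde arm, 2-iodoallyl arm) closes the carbocycle in one operation, leaving a C1 allylic alcohol and an exocyclic C10=C14 methylene. Transannular addition of the C3 hydroxyl across this alkene sets C10; oxidation and dehydrogenation then unveil the 3(2H)-furanone.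

Key step: step 15

Remark on numbering and stereochemistry: germacranolide numbering is used throughout (C4 bears the C15 methyl, C5 the free OH, C6 the lactone oxygen, C8 the angelate, C11–C13 the α-methylene lactone). The C1 carbinol formed in step 15 is an inconsequential epimer mixture and is left unspecified in the SMILES of 17 and 18.

**Step 1**
Reactants: 1 methyl (S)-3-hydroxy-2-methylpropanoate
Product: 2 methyl (S)-3-[(tert-butyldimethylsilyl)oxy]-2-methylpropanoate
Conditions: TBSCl, imidazole, CH2Cl2, 0 °C to rt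
Reagents that add atoms: tert-butyldimethylsilyl chloride, CC(C)(C)[Si](C)(C)Cl
Why: Imidazole-promoted silylation of the primary alcohol; the C4 stereocenter is untouched.

**Step 2**
Reactants: 2 methyl (S)-3-[(tert-butyldimethylsilyl)oxy]-2-methylpropanoate
Product: 3 (S)-3-[(tert-butyldimethylsilyl)oxy]-2-methylpropanal
Conditions: iBu2AlH, CH2Cl2, −78 °C; Rochelle salt work-up; used crude
Reagents that add atoms: none
Why: Partial ester reduction with iBu2AlH stops at the aluminium hemiacetal at −78 °C, and the cold non-basic work-up should leave the α-stereocenter intact.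

**Step 3**
Reactants: 3 (S)-3-[(tert-butyldimethylsilyl)oxy]-2-methylpropanal
Product: 4 (3S,4S,5S)-6-[(tert-butyldimethylsilyl)oxy]-3-(methoxymethoxy)-5-methylhex-1-en-4-ol
Conditions: allyl methoxymethyl ether, s-BuLi, THF, −78 °C; (+)-Ipc2BOMe; BF3·OEt2; then 3, −78 °C; NaOH, H2O2
Reagents that add atoms: allyl methoxymethyl ether, C=CCOCOC
Why: Brown alkoxyallylboration through a closed chair transition state: the (Z)-γ-alkoxyallyl geometry gives the C5-OH/C6-OMOM syn pair, and the isopinocampheyl groups from (−)-α-pinene direct addition to the Re face of the aldehyde (anti-Felkin, C4/C5 anti, also the intrinsic preference of Z-allylboranes), setting C5 and C6 (both S).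

**Step 4**
Reactants: 4 (3S,4S,5S)-6-[(tert-butyldimethylsilyl)oxy]-3-(methoxymethoxy)-5-methylhex-1-en-4-ol
Product: 5 (3S,4S,5S)-4,6-bis[(tert-butyldimethylsilyl)oxy]-3-(methoxymethoxy)-5-methylhex-1-ene
Conditions: TBSOTf, 2,6-lutidine, CH2Cl2, −78 to 0 °C
Reagents that add atoms: tert-butyldimethylsilyl triflate, CC(C)(C)[Si](C)(C)OS(=O)(=O)C(F)(F)F
Why: Silylation of the hindered secondary C5 alcohol with the silyl triflate; this group stays until the last step.

**Step 5**
Reactants: 5 (3S,4S,5S)-4,6-bis[(tert-butyldimethylsilyl)oxy]-3-(methoxymethoxy)-5-methylhex-1-ene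
Product: 6 (3S,4S,5S)-4,6-bis[(tert-butyldimethylsilyl)oxy]-5-methylhex-1-en-3-ol
Conditions: Me2BBr, CH2Cl2, −78 °C; then aq. NaHCO3, THF
Reagents that add atoms: none
Why: Acetal cleavage of the MOM ether by the bromoborane via a bromomethyl ether that hydrolyses on work-up; at −78 °C the two silyl ethers and the alkene should survive.

**Step 6**
Reactants: 6 (3S,4S,5S)-4,6-bis[(tert-butyldimethylsilyl)oxy]-5-methylhex-1-en-3-ol
Product: 7 (3S,4S,5S)-4,6-bis[(tert-butyldimethylsilyl)oxy]-5-methylhex-1-en-3-yl 2-(bromomethyl)prop-2-enoate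
Conditions: 2-(bromomethyl)acrylic acid, DCC, DMAP (cat.), CH2Cl2, 0 °C
Reagents that add atoms: 2-(bromomethyl)acrylic acid, C=C(CBr)C(=O)O
Why: Steglich esterification of the allylic C6 alcohol; low temperature and only catalytic DMAP keep the allylic bromide from being displaced.

**Step 7**
Reactants: 7 (3S,4S,5S)-4,6-bis[(tert-butyldimethylsilyl)oxy]-5-methylhex-1-en-3-yl 2-(bromomethyl)prop-2-enoate
Product: 8 (5S)-3-(bromomethyl)-5-[(1S,2S)-1,3-bis[(tert-butyldimethylsilyl)oxy]-2-methylpropyl]furan-2(5H)-one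
Conditions: second-generation Grubbs catalyst (5 mol%), toluene, 80 °C
Reagents that add atoms: none
Why: Ring-closing metathesis of the acrylate with the C6 vinyl group closes the butenolide with loss of ethene; the C6 stereocenter is not involved.

**Step 8**
Reactants: 9 but-3-yn-1-ol
Product: 10 3-iodobut-3-en-1-ol
Conditions: NaI, TMSCl, H2O, MeCN, rt
Reagents that add atoms: sodium iodide, [Na+].[I-]
Why: Markovnikov hydroiodination of the terminal alkyne by HI generated in situ gives the 2-iodo-1-alkene.

**Step 9**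
Reactants: 10 3-iodobut-3-en-1-ol
Product: 11 3-iodobut-3-enal
Conditions: Dess–Martin periodinane, NaHCO3, CH2Cl2, 0 °C; used crude at once
Reagents that add atoms: none
Why: Buffered Dess–Martin oxidation avoids base, so the β,γ-alkene should not move into conjugation.

**Step 10**
Reactants: 8 (5S)-3-(bromomethyl)-5-[(1S,2S)-1,3-bis[(tert-butyldimethylsilyl)oxy]-2-methylpropyl]furan-2(5H)-one; 11 3-iodobut-3-enal
Product: 12 (4R,5S)-5-[(1S,2S)-1,3-bis[(tert-butyldimethylsilyl)oxy]-2-methylpropyl]-4-[(1S)-1-hydroxy-3-iodobut-3-en-1-yl]-3-methylidenedihydrofuran-2(3H)-one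
Conditions: In powder, THF/H2O (1:1), rt
Reagents that add atoms: none
Why: Indium-mediated Barbier allylation: the allylindium from 8 reacts at its γ-carbon C7 (SE2′) through a chair transition state on the lactone face anti to the C6 side chain (trans-lactone, 7R), and the ring-fixed E-type geometry of the allyl unit sets 8S; the alkenyl iodide is inert to indium.

**Step 11**
Reactants: 12 (4R,5S)-5-[(1S,2S)-1,3-bis[(tert-butyldimethylsilyl)oxy]-2-methylpropyl]-4-[(1S)-1-hydroxy-3-iodobut-3-en-1-yl]-3-methylidenedihydrofuran-2(3H)-one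
Product: 13 C8 angelate of 12
Conditions: angelic acid, 2,4,6-trichlorobenzoyl chloride, Et3N, toluene, rt; then 12, toluene, 80 °C (no DMAP)
Reagents that add atoms: angelic acid [(Z)-2-methylbut-2-enoic acid], C/C=C(/C)C(=O)O
Why: Yamaguchi esterification through the mixed anhydride; omitting nucleophilic catalysts should prevent Z-to-E isomerization to the tiglate.

**Step 12**
Reactants: 13 C8 angelate of 12
Product: 14 C3 primary alcohol (C5-O-TBS retained)
Conditions: HF·pyridine, pyridine, THF, 0 °C
Reagents that add atoms: none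
Why: Buffered HF·pyridine removes the primary silyl ether much faster than the hindered secondary one.

**Step 13**
Reactants: 14 C3 primary alcohol (C5-O-TBS retained)
Product: 15 C3 aldehyde
Conditions: Dess–Martin periodinane, NaHCO3, CH2Cl2, 0 °C to rt
Reagents that add atoms: none
Why: Mild Dess–Martin oxidation leaves the α-methyl stereocenter, the enoates and the alkenyl iodide untouched.

**Step 14**
Reactants: 15 C3 aldehyde
Product: 16 (3R)-β-hydroxy aldehyde (C1 aldehyde, free C3 hydroxyl)
Conditions: tert-butyldimethyl(vinyloxy)silane, BF3·OEt2, CH2Cl2, −78 °C; aq. NaHCO3; used crude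
Reagents that add atoms: tert-butyldimethyl(vinyloxy)silane, C=CO[Si](C)(C)C(C)(C)C
Why: Mukaiyama aldol through an open transition state: Felkin addition to the α-methyl aldehyde is reinforced by 1,3-anti induction from the C5 silyloxy group (anti α-methyl-β-silyloxy aldehyde), setting 3R, the configuration whose oxygen can later bridge to C10 on the required face.

**Step 15**
Reactants: 16 (3R)-β-hydroxy aldehyde (C1 aldehyde, free C3 hydroxyl)
Product: 17 ten-membered 1,3-diol with exocyclic C10=C14 methylene
Conditions: CrCl2 (10 equiv), NiCl2 (cat.), DMSO/THF, rt, 2 mM, slow addition of 16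
Reagents that add atoms: none
Why: NiCl2 is reduced by CrCl2 to zerovalent nickel, which inserts into the C10–I bond; transmetalation gives an alkenyl species of trivalent chromium that adds to the C1 aldehyde, and the chromium alkoxide is released on work-up. This is the Nozaki–Hiyama–Kishi macrocyclization of iodoalkene aldehydes, the standard closure of medium-ring 2-methylene cycloalkanols. The ten-membered carbocycle (C1 to C10) is closed by intramolecular 1,2-addition of the C10 alkenyl metal to the C1 carbonyl (10-exo-trig with respect to the C=O). The only new stereocenter, the C1 carbinol, is not controlled and need not be, since step 17 oxidizes it; C10 stays sp2 and is set in step 16 from C3. The step needs chemoselectivity for the aldehyde over the lactone, the two enoates and the free C3 hydroxyl, which the aldehyde-selective, non-basic organochromium reagent secures, and ring closure over oligomerization, which high dilution and the conformational bias of the trans-lactone carrying both arms should secure.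

**Step 16**
Reactants: 17 ten-membered 1,3-diol with exocyclic C10=C14 methylene
Product: 18 (3R,10R)-3,10-epoxy (tetrahydrofuran-bridged) C1 alcohol
Conditions: [PtCl2(H2C=CH2)]2 (cat.), P(4-CF3C6H4)3, Cl2CHCHCl2, 70 °C
Reagents that add atoms: none
Why: Platinum-catalyzed intramolecular hydroalkoxylation of a γ-hydroxy alkene: anti attack of the C3 hydroxyl on the alkene bound to divalent platinum at the more substituted carbon C10 (5-exo, Markovnikov) and protonolysis of the C14–Pt bond give the C14 methyl; C10 (R) is dictated by C3 because the six-carbon tether C4–C9 can only span the new tetrahydrofuran cis.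

**Step 17**
Reactants: 18 (3R,10R)-3,10-epoxy (tetrahydrofuran-bridged) C1 alcohol
Product: 19 bridged tetrahydrofuran-3-one (C1 ketone)
Conditions: Dess–Martin periodinane, NaHCO3, CH2Cl2, rt
Reagents that add atoms: none
Why: Dess–Martin oxidation of the only free alcohol converges both C1 epimers to one ketone.

**Step 18**
Reactants: 19 bridged tetrahydrofuran-3-one (C1 ketone)
Product: 21 5-O-TBS-rufescenolide B, via trimethylsilyl enol ether 20 (not isolated)
Conditions: TMSOTf, Et3N, CH2Cl2, 0 °C; then Pd(OAc)2, MeCN, rt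
Reagents that add atoms: none
Why: Saegusa–Ito dehydrogenation: enolization can only go toward C2 because C10 is quaternary, and β-hydride elimination of the C3–H from the palladium enolate installs the C2=C3 bond of the 3(2H)-furanone while removing the temporary C3 stereocenter.

**Step 19**
Reactants: 21 5-O-TBS-rufescenolide B
Product: 22 rufescenolide B
Conditions: HF·pyridine, THF, 0 °C to rt
Reagents that add atoms: none
Why: Fluoride-mediated cleavage of the secondary silyl ether under mildly acidic conditions should leave the angelate, the α-methylene lactone and the furanone untouched.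

**Compound list**

1 | methyl (S)-3-hydroxy-2-methylpropanoate (Roche ester) | COC(=O)[C@@H](C)CO | starting material
2 | methyl (S)-3-[(tert-butyldimethylsilyl)oxy]-2-methylpropanoate | COC(=O)[C@@H](C)CO[Si](C)(C)C(C)(C)C | intermediate
3 | (S)-3-[(tert-butyldimethylsilyl)oxy]-2-methylpropanal | O=C[C@@H](C)CO[Si](C)(C)C(C)(C)C | intermediate
4 | (3S,4S,5S)-6-[(tert-butyldimethylsilyl)oxy]-3-(methoxymethoxy)-5-methylhex-1-en-4-ol | C=C[C@H](OCOC)[C@@H](O)[C@@H](C)CO[Si](C)(C)C(C)(C)C | intermediate
5 | (3S,4S,5S)-4,6-bis[(tert-butyldimethylsilyl)oxy]-3-(methoxymethoxy)-5-methylhex-1-ene | C=C[C@H](OCOC)[C@@H](O[Si](C)(C)C(C)(C)C)[C@@H](C)CO[Si](C)(C)C(C)(C)C | intermediate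
6 | (3S,4S,5S)-4,6-bis[(tert-butyldimethylsilyl)oxy]-5-methylhex-1-en-3-ol | C=C[C@H](O)[C@@H](O[Si](C)(C)C(C)(C)C)[C@@H](C)CO[Si](C)(C)C(C)(C)C | intermediate
7 | (3S,4S,5S)-4,6-bis[(tert-butyldimethylsilyl)oxy]-5-methylhex-1-en-3-yl 2-(bromomethyl)prop-2-enoate | C=C[C@H](OC(=O)C(=C)CBr)[C@@H](O[Si](C)(C)C(C)(C)C)[C@@H](C)CO[Si](C)(C)C(C)(C)C | intermediate
8 | (5S)-3-(bromomethyl)-5-[(1S,2S)-1,3-bis[(tert-butyldimethylsilyl)oxy]-2-methylpropyl]furan-2(5H)-one | O=C1O[C@H]([C@@H](O[Si](C)(C)C(C)(C)C)[C@@H](C)CO[Si](C)(C)C(C)(C)C)C=C1CBr | intermediate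
9 | but-3-yn-1-ol | C#CCCO | starting material
10 | 3-iodobut-3-en-1-ol | C=C(I)CCO | intermediate
11 | 3-iodobut-3-enal | C=C(I)CC=O | intermediate
12 | (4R,5S)-5-[(1S,2S)-1,3-bis[(tert-butyldimethylsilyl)oxy]-2-methylpropyl]-4-[(1S)-1-hydroxy-3-iodobut-3-en-1-yl]-3-methylidenedihydrofuran-2(3H)-one | C=C1C(=O)O[C@H]([C@@H](O[Si](C)(C)C(C)(C)C)[C@@H](C)CO[Si](C)(C)C(C)(C)C)[C@H]1[C@@H](O)CC(I)=C | intermediate
13 | C8 angelate of 12 | C=C1C(=O)O[C@H]([C@@H](O[Si](C)(C)C(C)(C)C)[C@@H](C)CO[Si](C)(C)C(C)(C)C)[C@H]1[C@@H](OC(=O)/C(C)=C\C)CC(I)=C | intermediate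
14 | C3 primary alcohol (C5-O-TBS retained) | C=C1C(=O)O[C@H]([C@@H](O[Si](C)(C)C(C)(C)C)[C@@H](C)CO)[C@H]1[C@@H](OC(=O)/C(C)=C\C)CC(I)=C | intermediate
15 | C3 aldehyde | C=C1C(=O)O[C@H]([C@@H](O[Si](C)(C)C(C)(C)C)[C@@H](C)C=O)[C@H]1[C@@H](OC(=O)/C(C)=C\C)CC(I)=C | intermediate
16 | (3R)-β-hydroxy aldehyde (C1 aldehyde, free C3 hydroxyl) | C=C1C(=O)O[C@H]([C@@H](O[Si](C)(C)C(C)(C)C)[C@@H](C)[C@H](O)CC=O)[C@H]1[C@@H](OC(=O)/C(C)=C\C)CC(I)=C | intermediate
17 | ten-membered 1,3-diol with exocyclic C10=C14 methylene (C1 epimers) | C=C1C(=O)O[C@@H]2[C@@H](O[Si](C)(C)C(C)(C)C)[C@@H](C)[C@H](O)CC(O)C(=C)C[C@H](OC(=O)/C(C)=C\C)[C@@H]12 | intermediate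
18 | (3R,10R)-3,10-epoxy (tetrahydrofuran-bridged) C1 alcohol (C1 epimers) | C=C1C(=O)O[C@@H]2[C@@H](O[Si](C)(C)C(C)(C)C)[C@@H](C)[C@H]3CC(O)[C@@](C)(C[C@H](OC(=O)/C(C)=C\C)[C@@H]12)O3 | intermediate
19 | bridged tetrahydrofuran-3-one (C1 ketone) | C=C1C(=O)O[C@@H]2[C@@H](O[Si](C)(C)C(C)(C)C)[C@@H](C)[C@H]3CC(=O)[C@@](C)(C[C@H](OC(=O)/C(C)=C\C)[C@@H]12)O3 | intermediate
20 | trimethylsilyl enol ether of 19 (C1=C2) | C=C1C(=O)O[C@@H]2[C@@H](O[Si](C)(C)C(C)(C)C)[C@@H](C)[C@H]3C=C(O[Si](C)(C)C)[C@@](C)(C[C@H](OC(=O)/C(C)=C\C)[C@@H]12)O3 | intermediate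
21 | 5-O-TBS-rufescenolide B | C=C1C(=O)O[C@@H]2[C@@H](O[Si](C)(C)C(C)(C)C)[C@@H](C)C3=CC(=O)[C@@](C)(C[C@H](OC(=O)/C(C)=C\C)[C@@H]12)O3 | intermediate
22 | rufescenolide B | C=C1C(=O)O[C@@H]2[C@@H](O)[C@@H](C)C3=CC(=O)[C@@](C)(C[C@H](OC(=O)/C(C)=C\C)[C@@H]12)O3 | target

**Step count and risks**

Total step count: 19. Longest linear sequence: 17 steps (steps 1–7 and 10–19); steps 8–9 make the second fragment.

Steps most likely to fail:

Step 15. Ring closure may lose to intermolecular coupling or proto-deiodination, and the free β-hydroxy aldehyde may bind chromium as an alkoxide or undergo retro-aldol cleavage before it cyclizes. The fallback sets out from 16 and removes the hydroxyl from play: silylation (TESOTf, 2,6-lutidine, CH2Cl2, −78 °C) should give the C3 triethylsilyl ether aldehyde F1, ring closure of F1 with CrCl2/NiCl2 under high dilution should give the macrocyclic C3 triethylsilyl ether F2, and PPTS in MeOH at 0 °C should release the C3 hydroxyl and return to 17.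

Step 14. The newly formed aldehyde may compete with 15 for the enol silane (over-addition, oligomerization), and Felkin control may erode. The fallback sets out from 15 and introduces the two carbons as an allyl group: allyltrimethylsilane with BF3·OEt2 at −78 °C (Felkin-selective Hosomi–Sakurai allylation) should give the (3R)-homoallylic alcohol F3. Dihydroxylation of its electron-rich monosubstituted alkene (K2OsO4·2H2O cat., NMO, acetone/H2O), in preference to the enoates and the iodoalkene, should give the triol F4, and NaIO4 cleavage of the terminal diol returns to 16.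

Step 16. The Lewis acidic platinum catalyst may ionize or isomerize the allylic C1 alcohol, or fail to turn over at the hindered 1,1-disubstituted alkene. The fallback sets out from 17 and uses an onium pathway: NIS with NaHCO3 in MeCN in the dark should give, by 5-exo iodoetherification under the same C3-to-C10 stereochemical relay, the iodomethyl tetrahydrofuran F5, and radical deiodination (Bu3SnH, Et3B/air, toluene, 0 °C, slow addition) returns to 18.

**Further compounds**

F1 | step 15 | C3 triethylsilyl ether of aldehyde 16 | C=C1C(=O)O[C@H]([C@@H](O[Si](C)(C)C(C)(C)C)[C@@H](C)[C@H](O[Si](CC)(CC)CC)CC=O)[C@H]1[C@@H](OC(=O)/C(C)=C\C)CC(I)=C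
F2 | step 15 | C3 triethylsilyl ether of macrocycle 17 (C1 epimers) | C=C1C(=O)O[C@@H]2[C@@H](O[Si](C)(C)C(C)(C)C)[C@@H](C)[C@H](O[Si](CC)(CC)CC)CC(O)C(=C)C[C@H](OC(=O)/C(C)=C\C)[C@@H]12
F3 | step 14 | (3R)-homoallylic alcohol from allylation of 15 | C=C1C(=O)O[C@H]([C@@H](O[Si](C)(C)C(C)(C)C)[C@@H](C)[C@H](O)CC=C)[C@H]1[C@@H](OC(=O)/C(C)=C\C)CC(I)=C
F4 | step 14 | triol from dihydroxylation of F3 (new carbinol as a mixture) | C=C1C(=O)O[C@H]([C@@H](O[Si](C)(C)C(C)(C)C)[C@@H](C)[C@H](O)CC(O)CO)[C@H]1[C@@H](OC(=O)/C(C)=C\C)CC(I)=C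
F5 | step 16 | (3R,10R)-3,10-epoxy C14 iodide (iodomethyl tetrahydrofuran; C1 epimers) | C=C1C(=O)O[C@@H]2[C@@H](O[Si](C)(C)C(C)(C)C)[C@@H](C)[C@H]3CC(O)[C@@](CI)(C[C@H](OC(=O)/C(C)=C\C)[C@@H]12)O3
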